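**Plan**
Ring B is numbered C1 (OH), C2 (O–ring A), C3 (CH3), C4 (OCH3), C5 (H), C6 (isopropyl). Ring A is the 2-isopropyl-4-methoxy-5-methylphenyl group.
Retrosynthesis: the C6 isopropyl group is traced back to CO2CH3. Ring B is then opened at C5–C6 and C2–C3, and last the ArO–CH2 bond and the ring A C–OH bond are cut.
Enabling feature: C6–C1–C2 of ring B (carbon substituent, OH, OAr) is the C2–C3–C4 chain of a 4-aryloxyacetoacetate. C3–C4–C5 (CH3, OCH3, H) is 2-methoxy-3-oxobutanal, used as its dimethylamino enaminone, so the two open-chain pieces define all six positions.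
Forward: ring A comes from carvacrol and is oxygenated para to its methylated oxygen. The phenol is alkylated at an sp3 carbon, ring B closes around that oxygen in one [3+3] condensation, and the ester becomes isopropyl.
Stereochemistry: the target has no stereocentre and no configured double bond, so nothing has to be set. The Z geometry of the enaminone is lost in the ring closure.

Key step: step 6

Assumption: the two transient intermediates of the key step equilibrate through enolates, so they are written without stereodescriptors, and none of their stereo-elements survives aromatisation.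

Step 1
Reactants: 1 carvacrol (5-isopropyl-2-methylphenol)
Product: 2 carvacrol methyl ether (4-isopropyl-2-methoxy-1-methylbenzene)
Conditions: MeI, K2CO3, acetone, reflux
Reagents that add atoms: iodomethane, CI
Why: Williamson ether synthesis of an unhindered phenoxide with iodomethane, which locks the oxygen next to the ring methyl group as the ring A methoxy group.

Step 2
Reactants: 2 carvacrol methyl ether
Product: 3 1-bromo-2-isopropyl-4-methoxy-5-methylbenzene
Conditions: NBS, MeCN, 0 °C to rt, dark
Reagents that add atoms: N-bromosuccinimide, O=C1CCC(=O)N1Br
Why: Electrophilic aromatic bromination with NBS in acetonitrile goes para to the methoxy group, a site also activated by the ortho isopropyl group, whereas the free ortho position is wedged between OCH3 and isopropyl and the third free position lies meta to the methoxy group.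

Step 3
Reactants: 3 1-bromo-2-isopropyl-4-methoxy-5-methylbenzene
Product: 6 2-isopropyl-4-methoxy-5-methylphenol, via aryllithium 4 (not isolated), via dimethyl arylboronate 5 (not isolated)
Conditions: n-BuLi, THF, −78 °C; B(OMe)3, −78 °C to rt; AcOH, 30% aq. H2O2, 0 °C to rt
Reagents that add atoms: hydrogen peroxide, OO; n-butyllithium, [Li]CCCC (lithium of 4 only); trimethyl borate, COB(OC)OC (boron and methoxy groups of 5 only)
Why: Bromine–lithium exchange, trapping with the borate ester and peroxide oxidation of the arylboronate (1,2-shift of aryl from boron to oxygen) exchange Br for OH at the same carbon, so the regiochemistry of step 2 is carried over unchanged.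

Step 4
Reactants: 6 2-isopropyl-4-methoxy-5-methylphenol; 7 methyl 4-chloroacetoacetate (methyl 4-chloro-3-oxobutanoate)
Product: 8 methyl 4-(2-isopropyl-4-methoxy-5-methylphenoxy)-3-oxobutanoate
Conditions: NaH (2.2 equiv), THF–DMF, 0 °C; slow addition of 7, 0 to 50 °C; aq. HCl work-up
Reagents that add atoms: none
Why: Williamson-type SN2 displacement of the primary, carbonyl-activated chloride by the sodium phenoxide, run on the sodium enolate of 7 so that its acidic methylene is masked, as is standard for making 4-alkoxy- and 4-aryloxyacetoacetates.

Step 5
Reactants: 9 methoxyacetone (1-methoxypropan-2-one); 10 N,N-dimethylformamide dimethyl acetal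
Product: 11 (Z)-4-(dimethylamino)-3-methoxybut-3-en-2-one
Conditions: neat, 10 (1.05 equiv), 95 °C, MeOH distilled off; vacuum distillation
Reagents that add atoms: none
Why: Aminomethylenation of a CH-acidic ketone by a formamide acetal, expected at the methylene because the methoxy group makes it the more acidic and faster enolising α-position (the carbon through which methoxyacetone also reacts in amine-catalysed aldol and Mannich reactions), the push–pull alkene settling in the Z form with NMe2 anti to the acetyl group.

Step 6
Reactants: 8 methyl 4-(2-isopropyl-4-methoxy-5-methylphenoxy)-3-oxobutanoate; 11 (Z)-4-(dimethylamino)-3-methoxybut-3-en-2-one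
Product: 14 methyl 2-hydroxy-3-(2-isopropyl-4-methoxy-5-methylphenoxy)-5-methoxy-4-methylbenzoate, via open-chain enedione 12 (not isolated), via cyclic aldol 13 (not isolated)
Conditions: NaOMe (2.5 equiv), MeOH, rt then reflux under a slow N2 sweep; aq. HCl work-up
Reagents that add atoms: none
Why: Methoxide converts 8 into the enolate of its ester-flanked methylene (future C6), which adds to the aminomethylene carbon of 11 (future C5) and expels dimethylamine by addition–elimination, giving 12 as a delocalised sodium salt. Proton transfer then exposes the enolate of the aryloxy-bearing methylene (future C2), which attacks the acetyl carbonyl (future C3) in a 6-(enolendo)-exo-trig aldol closure to 13, the only ring formed, and E1cB loss of water followed by enolisation of the C1 ketone gives the sodium salt of 14, set free by acid. The closest known reaction type is the Michael–aldol [3+3] benzannulation of β-keto esters with hydroxymethylene ketones, β-alkoxy enones or enaminones, which ends in salicylates. No stereocentre is created in 14, and the labile ones of 12 and 13 vanish on aromatisation. The orientation needs C6 to bond to the CH terminus and not to the ketone, which is secured because with alkoxide only the doubly activated carbon of 8 is nucleophilic at first and because an enaminone takes up soft carbanions at its β-carbon while its carbonyl group is deactivated as a vinylogous amide. Two diversions have to be beaten: lactonisation of the acetyl enolate oxygen onto the ester, which methoxide in methanol reverses so that the 2-pyranone drains into the irreversible aromatisation, and aldol attack of the acetyl CH3 on the C1 ketone, which is disfavoured because the ArO-substituted methylene is the more acidic carbon and the α-methoxy ketone the better electrophile.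

Step 7
Reactants: 14 methyl 2-hydroxy-3-(2-isopropyl-4-methoxy-5-methylphenoxy)-5-methoxy-4-methylbenzoate
Product: 16 6-(2-hydroxypropan-2-yl)-2-(2-isopropyl-4-methoxy-5-methylphenoxy)-4-methoxy-3-methylphenol, via methyl ketone 15 (not isolated)
Conditions: MeMgBr (5 equiv), THF, 0 °C to reflux; aq. NH4Cl
Reagents that add atoms: methylmagnesium bromide, C[Mg]Br
Why: Double Grignard addition to the ester through ketone 15 after one equivalent has been spent on the phenol, a standard conversion of salicylates into 2-(2-hydroxyaryl)propan-2-ols that leaves the aryl ethers untouched.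

Step 8
Reactants: 16 6-(2-hydroxypropan-2-yl)-2-(2-isopropyl-4-methoxy-5-methylphenoxy)-4-methoxy-3-methylphenol
Product: 17 6-isopropyl-2-(2-isopropyl-4-methoxy-5-methylphenoxy)-4-methoxy-3-methylphenol (target, CNP0271085.0)
Conditions: Et3SiH (3 equiv), CF3CO2H, CH2Cl2, 0 °C to rt
Reagents that add atoms: none
Why: Ionic hydrogenation, in which trifluoroacetic acid ionises the tertiary benzylic alcohol to a cation stabilised by the ortho hydroxyl group (ortho-quinone methide character) and triethylsilane delivers hydride to it, while the aryl ethers and the free phenol are inert.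

**Compound list**
1 | carvacrol (5-isopropyl-2-methylphenol) | Cc1ccc(C(C)C)cc1O | starting material
2 | carvacrol methyl ether (4-isopropyl-2-methoxy-1-methylbenzene) | COc1cc(C(C)C)ccc1C | intermediate
3 | 1-bromo-2-isopropyl-4-methoxy-5-methylbenzene | COc1cc(C(C)C)c(Br)cc1C | intermediate
4 | (2-isopropyl-4-methoxy-5-methylphenyl)lithium | COc1cc(C(C)C)c([Li])cc1C | intermediate
5 | dimethyl (2-isopropyl-4-methoxy-5-methylphenyl)boronate | COc1cc(C(C)C)c(B(OC)OC)cc1C | intermediate
6 | 2-isopropyl-4-methoxy-5-methylphenol | COc1cc(C(C)C)c(O)cc1C | intermediate
7 | methyl 4-chloroacetoacetate | COC(=O)CC(=O)CCl | starting material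
8 | methyl 4-(2-isopropyl-4-methoxy-5-methylphenoxy)-3-oxobutanoate | COC(=O)CC(=O)COc1cc(C)c(OC)cc1C(C)C | intermediate
9 | methoxyacetone | COCC(C)=O | starting material
10 | N,N-dimethylformamide dimethyl acetal | COC(OC)N(C)C | starting material
11 | (Z)-4-(dimethylamino)-3-methoxybut-3-en-2-one | CC(=O)/C(OC)=C/N(C)C | intermediate
12 | methyl 2-[(2-isopropyl-4-methoxy-5-methylphenoxy)acetyl]-4-methoxy-5-oxohex-2-enoate (configurationally labile) | COC(=O)C(=CC(OC)C(C)=O)C(=O)COc1cc(C)c(OC)cc1C(C)C | intermediate
13 | methyl 4-hydroxy-5-(2-isopropyl-4-methoxy-5-methylphenoxy)-3-methoxy-4-methyl-6-oxocyclohex-1-ene-1-carboxylate (diastereomer mixture) | COC(=O)C1=CC(OC)C(C)(O)C(Oc2cc(C)c(OC)cc2C(C)C)C1=O | intermediate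
14 | methyl 2-hydroxy-3-(2-isopropyl-4-methoxy-5-methylphenoxy)-5-methoxy-4-methylbenzoate | COC(=O)c1cc(OC)c(C)c(Oc2cc(C)c(OC)cc2C(C)C)c1O | intermediate
15 | 1-[2-hydroxy-3-(2-isopropyl-4-methoxy-5-methylphenoxy)-5-methoxy-4-methylphenyl]ethan-1-one | CC(=O)c1cc(OC)c(C)c(Oc2cc(C)c(OC)cc2C(C)C)c1O | intermediate
16 | 6-(2-hydroxypropan-2-yl)-2-(2-isopropyl-4-methoxy-5-methylphenoxy)-4-methoxy-3-methylphenol | CC(C)(O)c1cc(OC)c(C)c(Oc2cc(C)c(OC)cc2C(C)C)c1O | intermediate
17 | 6-isopropyl-2-(2-isopropyl-4-methoxy-5-methylphenoxy)-4-methoxy-3-methylphenol | COc1cc(C(C)C)c(Oc2c(C)c(OC)cc(C(C)C)c2O)cc1C | target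

**Count and risks**
Total steps: 8. Longest linear sequence: 7 steps (steps 1, 2, 3, 4, 6, 7, 8, from carvacrol). Step 5 is the one-step side branch.

Step 6. The cascade may stop after the first C–C bond. The delocalised anion of 12 may resist the second enolisation, be drained by lactonisation or by retro-Claisen loss of the aryloxyacetyl group, or close in the opposite aldol sense. The fallback takes ring B from the aromatic pool and makes the diaryl ether by Ullmann coupling. It sets out from 6 and comes back at 17. Iodination of 6 with NIS and catalytic TsOH in MeCN should go to the only free position ortho to the hydroxyl group and give 2-iodo-6-isopropyl-4-methoxy-3-methylphenol F1. BnBr and K2CO3 in DMF would give 2-(benzyloxy)-3-iodo-1-isopropyl-5-methoxy-4-methylbenzene F2. Ullmann diaryl ether coupling of F2 with a second portion of 6 (CuI, picolinic acid, K3PO4, DMSO, 100 °C) would give the O-benzyl ether of the target, 2-(benzyloxy)-1-isopropyl-3-(2-isopropyl-4-methoxy-5-methylphenoxy)-5-methoxy-4-methylbenzene F3. Hydrogenolysis (H2, Pd/C, EtOAc) then gives 17.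

Step 5. Aminomethylenation may take place at the methyl terminus of the ketone, or at both α-positions, so that the three-carbon partner is obtained as a constitutional mixture. The fallback draws the partner from a skeleton that already fixes the constitution and exchanges the leaving group. It sets out from 8 and comes back at 14. Commercial 3,3-dimethoxybutan-2-one (CC(=O)C(C)(OC)OC) has the oxygenated carbon already next to the acetyl group. On heating with catalytic TsOH it should lose methanol to give 3-methoxybut-3-en-2-one F4. Br2 in CH2Cl2 at −78 °C adds to the enol ether to give racemic 3,4-dibromo-3-methoxybutan-2-one F5. Et3N removes HBr from it to give (Z)-4-bromo-3-methoxybut-3-en-2-one F6, whose geometry is of no consequence. F6 then takes the place of 11 in the condensation with 8 under NaOMe in MeOH. Bromide instead of dimethylamine is expelled in the addition–elimination, and the same intermediates 12 and 13 lead to 14.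

Step 4. Self-alkylation and self-condensation of the chloro keto ester enolate may outrun O-alkylation by the phenoxide, which is shielded by its ortho isopropyl group. The fallback builds the keto ester by two-carbon homologation of an aryloxyacetic acid. It sets out from 6 and comes back at 8. Chloroacetic acid and aqueous NaOH at reflux should convert 6 into 2-(2-isopropyl-4-methoxy-5-methylphenoxy)acetic acid F7. Coupling with Meldrum's acid (EDC·HCl, DMAP, CH2Cl2) would give 5-[1-hydroxy-2-(2-isopropyl-4-methoxy-5-methylphenoxy)ethylidene]-2,2-dimethyl-1,3-dioxane-4,6-dione F8. Methanolysis of F8 in refluxing MeOH–toluene gives 8.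

**Further compounds**
F1 | step 6 | 2-iodo-6-isopropyl-4-methoxy-3-methylphenol | Oc1c(I)c(C)c(OC)cc1C(C)C
F2 | step 6 | 2-(benzyloxy)-3-iodo-1-isopropyl-5-methoxy-4-methylbenzene | CC(C)c1cc(OC)c(C)c(I)c1OCc1ccccc1
F3 | step 6 | 2-(benzyloxy)-1-isopropyl-3-(2-isopropyl-4-methoxy-5-methylphenoxy)-5-methoxy-4-methylbenzene | COc1cc(C(C)C)c(Oc2c(C)c(OC)cc(C(C)C)c2OCc2ccccc2)cc1C
F4 | step 5 | 3-methoxybut-3-en-2-one | C=C(OC)C(C)=O
F5 | step 5 | 3,4-dibromo-3-methoxybutan-2-one (racemic) | CC(=O)C(Br)(OC)CBr
F6 | step 5 | (Z)-4-bromo-3-methoxybut-3-en-2-one | CC(=O)/C(OC)=C/Br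
F7 | step 4 | 2-(2-isopropyl-4-methoxy-5-methylphenoxy)acetic acid | OC(=O)COc1cc(C)c(OC)cc1C(C)C
F8 | step 4 | 5-[1-hydroxy-2-(2-isopropyl-4-methoxy-5-methylphenoxy)ethylidene]-2,2-dimethyl-1,3-dioxane-4,6-dione | CC1(C)OC(=O)C(=C(O)COc2cc(C)c(OC)cc2C(C)C)C(=O)O1
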